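I decide to reckon this flask by one number, the drain D: the pseudo-first-order constant with which dissolved target leaves, so that target stands at its making rate divided by D.

solid substrate 0.20 M; solid reagent 0.200 M; time 80 min

    target ⇌ isomer of the product (K1 = 15.8, k1 = 0.0643 min⁻¹)
    solid reagent ⇌ coupling partner, rate k2*(cs2 - [coupling partner]) while solid is left; crystals form when [coupling partner] > cs2 (cs2 = 0.14 M, k2 = 0.0671 min⁻¹)
    dissolved substrate + target → side product (k3 = 0.0576 M⁻¹ min⁻¹)
    solid product ⇌ target, rate k4*(cs4 - [target]) while solid is left; crystals form when [target] > cs4 (cs4 = 0.075 M, k4 = 0.331 min⁻¹)
    dissolved substrate + coupling partner ⇌ target (K5 = 1.8 M⁻¹, k5 = 0.169 M⁻¹ min⁻¹)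
    solid substrate ⇌ dissolved substrate, rate k6*(cs6 - [dissolved substrate]) while solid is left; crystals form when [dissolved substrate] > cs6 (cs6 = 0.10 M, k6 = 2.06 min⁻¹)

- percentages count the solid substrate that a species holds: one side product counts as two
- target is meant together with its solid product
- solid, in amounts per volume of the solution: solid substrate, solid product, solid reagent
- at the start none of the solid reagent is in solution
- at the start none of the solid substrate is in solution
- run time (flask): 80 min

* the target and solid product together standing at 80 min, as a percentage of the solid substrate charged
* the change that raises the amount of target and solid product together at 80 min, in percent of the solid substrate charged most ("none" if none brings more than 2 percentage points) (north / north-west / south / west / none)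
* amount of target and solid product together at 80 min, in percent of the solid substrate charged, after north

- north: doubling the solubility in step 6, all else as stated
- north-west: doubling the solubility in step 2, all else as stated
- south: doubling the dissolution coefficient of step 4, all else as stated
- west: doubling the dissolution coefficient of step 6, all else as stated

Let A, B, T and I be dissolved substrate, coupling partner, target and isomer of the product, in M. I take A at its solubility. Target then leaves back through the coupling, into the isomer and into side product:

D = 0.0939 min⁻¹ + 0.0643 min⁻¹ + 0.005760 min⁻¹ = 0.164 min⁻¹

Its half-life, 4.23 min, is far shorter than the run, so I treat T as a quasi-steady state. With B at its solubility too: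

T = 0.169 M⁻¹ min⁻¹ · 0.10 M · 0.14 M / D = 0.01443 M

Might target crystallise? The coupling's own ceiling, 0.02520 M, lies 0.474 decades below the solubility of target, so I expect no solid product.

Does B hold? Without the way back, the flow into the isomer over the run is about

0.0643 min⁻¹ · T · 80 min = 0.0742 M

Solubility plus flow makes 0.214 M, more than the reagent charged. Dissolution must also carry that flow, so B sits lower:

B = 0.14 M − 0.0643 min⁻¹ · T / 0.0671 min⁻¹ = 0.126 M

That lowers T to 0.01301 M. Yet the isomer returns. After a lag of 14.9 min it reaches

I = 0.0643 min⁻¹ · T · (80 min − lag) = 0.0544 M

My estimate is therefore

T = (0.169 M⁻¹ min⁻¹ · 0.10 M · B + 0.004070 min⁻¹ · I) / D = 0.01436 M, or 7.18% of the charge.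

Does A hold? Isomer, target and side product, which takes two of substrate, draw about 0.0820 M in my reckoning. This is less than the solid beyond saturation, 0.100 M, so I keep A at its solubility.

The forecast gives 7.2%, best change none, and 6.5% after north. Its ground: “Quasi-steady target is T ≈ 0.013 + 0.028·I.”

The simulation gives 7.00%, best change none, and 7.34% after north, whose gain of 0.34 percentage points is less than the margin 2 points.

In this flask the going into solution of solid substrate had half its turnover behind it by 0.904 min, and dissolved substrate stood at 49.8% at 80.0 min with 15.6% still solid. The going into solution of solid reagent reached that mark by 16.1 min and the coupling by 42.0 min, and the isomer stood at 22.9% at 80.0 min. The end readings, put over D, give 7.08%. The neighbour charged with 0.12 M ends with 0% solid substrate and 52.8% dissolved; its readings, with D reckoned at its own A, give 8.06%, and it stands at 8.30%.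

(The numbers are invented, and the outcome is calculated.)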